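At early times the ash flask gained product quickly, and I built a ladder of time scales from its readings; ash is itself the flask asked about, followed on to 8.0 d.

| flask | substrate | free enzyme | temperature | remark | time |
|---|---|---|---|---|---|
| ash | 0.010 M | 0.05 mol% | 37 °C | the very flask that is asked about, followed so far |  |
| maple | 0.020 M | 0.05 mol% | 22 °C | run made earlier |  |
| flask | 0.010 M | 0.05 mol% | 37 °C |  | 8.0 d |

| run | time / h | product / % | substrate / % |
|---|---|---|---|
| ash | 25.0 | 13.5 | 86.9 |
| ash | 48.0 | 19.8 | 79.4 |
| ash | 72.0 | 24.9 | 75.6 |
| ash | 96.0 | 27.7 | 72.3 |
| ash | 120 | 29.1 | 71.0 |
| ash | 144 | 30.0 | 70.2 |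
| maple | 3.00 | 0.6 | 99.0 |
| maple | 5.00 | 0.6 | 99.1 |
| maple | 8.00 | 1.3 | 98.5 |
| maple | 15.0 | 2.6 | 97.2 |
| maple | 25.0 | 5.0 | 95.3 |
| maple | 40.0 | 7.7 | 92.4 |

(readings scatter by 0.3 percentage points)

- winter: at 8.0 d take out 90% of the product then present, then wait 8.0 d
- summer: at 8.0 d add free enzyme, 100% of the amount charged, then wait 8.0 d
- midnight: change nothing and wait 8.0 d more
- spring: at 8.0 d raise the temperature by 20 K, then wait 8.0 d

- product that was removed still counts
- additions bring no volume worth counting

- product, in percent of the substrate first charged, at 8.0 d
- which option adds most product ("none" when 2 percentage points or less is all one gets) (winter / summer / midnight / spring / none)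
- product present, with what was taken out counted in, in percent of the substrate first charged, after summer
- product present, with what was taken out counted in, in percent of the substrate first charged, after spring

On the fastest rung, the enzyme at 0.05 mol% could hold very little of the charge, so product and substrate together stayed close to the charge throughout ash.

On the next rung stood the approach to the plateau. I measured the gap to the last ash reading at two times:

τ = time between the readings / ln(ratio of the gaps) = 40.0 h

The asked time is 4.80 such constants, longer, so I put product at 8.0 d a little above the last reading.

On the slowest rung lay the plateau itself. Colder maple reached 7.7% by 40.0 h and was still running straight, so it showed no plateau, and the readings could not separate a balance (thermodynamic control) from dying enzyme. I reckoned the balance branch as my own. There I followed one molecule: once taken out it stays product, while inside the flask it ends as product with a chance s, the product share 29.9%. With product near s, winter then gains: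

share taken out × s × (remainder of s) = 19 percentage points

The forecast took the other branch, "I lean, only moderately, towards enzyme dying": 30.8% now, summer best, 53% after summer, 31.2% after spring.

The flask gave 30.6%, and the best option was winter, gaining 19 points. Summer reached 31.0%, and spring fell to 6.18%.

    free enzyme → unfolded enzyme (k = 2.30 × 10⁻⁴ /h, Ea = 278 kJ/mol)
    substrate + free enzyme ⇌ complex (K = 25.0 /M, k = 7.20 × 10⁵ /M/h, Ea = 36.0 kJ/mol, ΔH = −1.00 kJ/mol)
    complex ⇌ free enzyme + product (K = 0.0180 M, k = 68.0 /h, Ea = 90.0 kJ/mol, ΔH = −81.0 kJ/mol)
    (constants at 37 °C)

The ash plateau was a balance because of the reverse step, complex to substrate + free enzyme: the run without it gave >99.9% at 8.0 d, not 30.6%. Taking 90% of 30.6% out and splitting the remainder by s, as read from ash, gave an estimated gain of 19 points; the winter flask itself gained 19 points. In the repeat at 52 °C, the product share was 9.40%, a third of s, with product at 9.40%.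

(Readings and results are calculated with constants of no real substance, noise included.)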